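The data stem from a simulated flask with constants of no real substance.

The first reading of the south-east run comes at 0.250 d, and from there to 5.00 d the target stays flat within the scatter of 1 percentage point, as it does in the north run. A flat stretch invites the bench rule of freezing it.

all flasks: substrate 0.41 M

| charge | reagent | remark | time |
|---|---|---|---|
| south-east | 0.19 M | run made earlier |  |
| north | 0.43 M | run made earlier |  |
| flask | 0.287 M |  | 8.0 d |

| run | time / d | target / % | isomer of the product A / % |
|---|---|---|---|
| south-east | 0.250 | 29.3 | 13.7 |
| south-east | 0.833 | 27.9 | 14.1 |
| south-east | 1.25 | 27.9 | 14.8 |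
| south-east | 2.08 | 28.9 | 13.8 |
| south-east | 3.00 | 29.2 | 15.5 |
| south-east | 4.00 | 28.9 | 13.0 |
| south-east | 5.00 | 28.9 | 15.1 |
| north | 0.417 | 64.5 | 29.1 |
| north | 0.625 | 63.6 | 26.8 |
| north | 0.833 | 63.8 | 25.6 |
| north | 1.25 | 64.8 | 27.1 |
| north | 2.08 | 63.5 | 26.5 |
| north | 3.00 | 64.1 | 27.4 |
| north | 5.00 | 64.7 | 26.9 |

(scatter of a reading: 1 percentage point)

- share of target in target plus isomer of the product A at 2.0 min
- share of target in target plus isomer of the product A at 2.5 h
- share of target in target plus isomer of the product A at 8.0 d
- which of target and isomer of the product A there is more of at 8.0 d

On its plateau the south-east run holds 28.7% of target and 14.3% of isomer of the product A. Their sum is nearly all of the 46.3% that c(reagent) makes of c(substrate) in that run, so reagent reads as the limiting reagent there. This gives 0.620 for the target yield on reagent, the amount of target standing on the plateau per amount of reagent charged.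

The flask also has less reagent than substrate, so this yield gives 43.4% of target. The south-east plateau has more target than isomer of the product A, with a share of 66.7%. But the frozen number was read on the plateau, and the readings begin after two of the asked times. The time 2.0 min lies a factor 180 before the first south-east reading, and 2.5 h a factor 2.40. This reckoning therefore claims nothing at 2.0 min and carries the share to 2.5 h with caution.

The forecast gives 68%, 68% and 68.2%, with target ahead: “I expect the share to be time-independent.”

The flask gives 93.0%, 67.9% and 67.9%, with target ahead, so the forecast and the flask part at 2.0 min. At 0.00308 d other conformer is being made 1.48 times as fast as it is used up, each step taken net. At 8.00 d the flask holds 43.7% of target against the 43.4% from the yield on reagent, and its own yield on reagent is 0.624.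

    substrate + reagent → target (k = 0.397 /M/min)
    reagent + other conformer → isomer of the product A (k = 1.22 /M/min)
    substrate ⇌ dormant form (K = 0.325, k = 2.03 /min)
    target ⇌ isomer of the product B (K = 0.130, k = 0.0191 /min)
    substrate ⇌ other conformer (K = 2.50, k = 0.0293 /min)

The neighbour charged with 0.17 M of reagent has less reagent than substrate, and the yield gives it 25.7% of target. The computed neighbour holds 25.7% of target at 8.00 d, with 0% of its reagent left.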